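**Plan**

- Retrosynthetic cuts: ring A at C4a–C5 and C8–C8a (C5–C8 come from an acetoacetyl unit carried as a dioxinone), ring C at C2–C3 and O1–C8a, and the B ring at the aryl–prenyl bond.
- Enabling feature: ring C without the arene, O1–C2(Ar)–C3–C4(=O)–C4a=C8a, is a 2-aryl-2,3-dihydro-4H-pyran-4-one, the formal [4+2] adduct of the aryl aldehyde C=O (C2, O1) with a 1-methoxy-3-silyloxybutadiene (C3, C4, C4a, C8a).
- Forward order: prenylated B-ring aldehyde (steps 1–2); ring C by catalytic asymmetric hetero-Diels–Alder annulation (step 3); C8–C8a by vinylogous Mukaiyama–Michael addition and Saegusa re-oxidation (steps 5–6); ring A last, by thermal acylketene closure of C4a–C5 (step 7).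
- Stereochemistry: C2 (S), the only stereocentre, is set by the chiral titanium catalyst in step 3; every later step is base-free, so the C2–O1 bond is not opened.

Key step: step 3

Ar = 4-methoxy-3-(3-methylbut-2-en-1-yl)phenyl. Atom labels O1, C2–C8a are those of the flavanone throughout.

Assumption: the (S)-H8-BINOL/Ti(IV) catalyst is taken to attack the Si face of the aryl aldehyde and so give the 2S pyranone; if the sense on this aldehyde is the opposite, the (R)-ligand is used and nothing else changes.

**Step 1**
Reactants: 1 3-bromo-4-methoxybenzaldehyde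
Product: 2 2-bromo-4-(dimethoxymethyl)-1-methoxybenzene
Conditions: HC(OMe)3, MeOH, cat. p-TsOH, rt; Et3N quench
Reagents that add atoms: trimethyl orthoformate, COC(OC)OC
Why: Acid-catalysed acetalisation with the orthoformate as water scavenger masks the formyl group against the aryllithium of step 2 (acetal protection).

**Step 2**
Reactants: 2 2-bromo-4-(dimethoxymethyl)-1-methoxybenzene; 3 1-bromo-3-methylbut-2-ene (prenyl bromide)
Product: 6 4-methoxy-3-(3-methylbut-2-en-1-yl)benzaldehyde, via aryllithium 4 (not isolated), via prenylated acetal 5 (not isolated)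
Conditions: n-BuLi, THF, −78 °C; CuBr·SMe2 (10 mol%), 3, −78 → 0 °C; then 1 M HCl, THF, rt
Reagents that add atoms: water, O
Why: Bromine–lithium exchange ortho to the methoxy group is fast at −78 °C, copper-catalysed allylic substitution by the aryl nucleophile takes place at the unhindered primary carbon of prenyl bromide (SN2, not SN2'), and dilute aqueous acid hydrolyses the dimethyl acetal without touching the trisubstituted alkene.

**Step 3**
Reactants: 6 4-methoxy-3-(3-methylbut-2-en-1-yl)benzaldehyde; 7 (E)-1-methoxy-3-(trimethylsilyloxy)buta-1,3-diene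
Product: 9 (2S)-2-Ar-2,3-dihydro-4H-pyran-4-one, via silyl aldol adduct 8 (not isolated)
Conditions: Ti(OiPr)4 (10 mol%), (S)-H8-BINOL (11 mol%), 4 Å MS, toluene, 0 °C; then TFA (cat.), CH2Cl2, 0 °C
Reagents that add atoms: none
Why: The Ti(IV)–(S)-H8-binaphtholate activates the formyl group and the silyl enol ether terminus of 7 adds to it in a Mukaiyama-aldol-like step (C2–C3), silyl transfer giving enone 8 and releasing the catalyst; catalytic TFA then makes the C2 oxygen add to the methoxy-bearing carbon (O1–C8a) and methanol is lost. The closest known reaction is the Ti–BINOL-type catalysed formal hetero-Diels–Alder reaction of aromatic aldehydes with this diene. Ring C, the only ring formed, closes by 6-endo-trig oxa-conjugate addition followed by β-elimination of methanol, so the net change is a [4+2] annulation of the C=O group onto the diene. The one new stereocentre, C2, is catalyst-controlled: the binaphtholate blocks one face of the Ti-bound aldehyde and the Si face is attacked. The step needs enantioface selectivity and chemoselectivity for the formyl group over the prenyl alkene. A non-enolisable, unhindered aryl aldehyde with a single Lewis-basic carbonyl serves the first, and the isolated trisubstituted alkene, meta to the reacting centre, should be inert to the Lewis acid at 0 °C and to catalytic TFA.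

**Step 4**
Reactants: 10 2,2,6-trimethyl-4H-1,3-dioxin-4-one
Product: 12 2,2-dimethyl-6-methylene-4-(tert-butyldimethylsilyloxy)-1,3-diox-4-ene, via lithium dienolate 11 (not isolated)
Conditions: LDA, THF, −78 °C; TBSCl, DMPU, −78 °C → rt
Reagents that add atoms: tert-butyldimethylsilyl chloride, CC(C)(C)[Si](C)(C)Cl
Why: Kinetic γ-deprotonation of the vinylogous ester and O-silylation of the dienolate (silyl dienol ether formation) is the standard entry to this vinylogous Mukaiyama donor.

**Step 5**
Reactants: 9 (2S)-2-Ar-2,3-dihydro-4H-pyran-4-one; 12 2,2-dimethyl-6-methylene-4-(tert-butyldimethylsilyloxy)-1,3-diox-4-ene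
Product: 13 (2S,6R)-2-Ar-4-(tert-butyldimethylsilyloxy)-6-[(2,2-dimethyl-4-oxo-4H-1,3-dioxin-6-yl)methyl]-3,6-dihydro-2H-pyran
Conditions: TBSOTf (0.3 equiv), 2,6-di-tert-butylpyridine (0.4 equiv), CH2Cl2, −78 °C; Et3N quench
Reagents that add atoms: none
Why: In this silyl-triflate-catalysed vinylogous Mukaiyama–Michael addition, O-silylation of the vinylogous ester gives a 4-silyloxy-oxocarbenium ion that the γ-carbon of 12 attacks at C8a (C8–C8a), axially and so trans to the C2 aryl group, and silyl transfer leaves the regiodefined C4=C4a enol ether; the new centre at C8a is relayed from C2 and is removed again in step 6, so a cis isomer would converge.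

**Step 6**
Reactants: 13 (2S,6R)-2-Ar-4-(tert-butyldimethylsilyloxy)-6-[(2,2-dimethyl-4-oxo-4H-1,3-dioxin-6-yl)methyl]-3,6-dihydro-2H-pyran
Product: 14 (2S)-6-[(2,2-dimethyl-4-oxo-4H-1,3-dioxin-6-yl)methyl]-2-Ar-2,3-dihydro-4H-pyran-4-one
Conditions: Pd(OAc)2 (1.1 equiv), MeCN, 25–40 °C
Reagents that add atoms: none
Why: In this Saegusa–Ito oxidation, Pd(II) converts the regiodefined silyl enol ether into the C4a-palladated ketone and syn β-hydride elimination of H8a restores the C4a=C8a enone, now carrying C8; C2 is untouched and the trisubstituted prenyl alkene is a poor ligand for Pd(II) under these conditions.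

**Step 7**
Reactants: 14 (2S)-6-[(2,2-dimethyl-4-oxo-4H-1,3-dioxin-6-yl)methyl]-2-Ar-2,3-dihydro-4H-pyran-4-one
Product: 17 (2S)-5,7-dihydroxy-2-[4-methoxy-3-(3-methylbut-2-en-1-yl)phenyl]-2,3-dihydro-4H-chromen-4-one (4'-O-methyllicoflavanone), via acylketene 15 (not isolated), via cyclohexadienone 16 (not isolated)
Conditions: toluene (0.005 M, slow addition), 110 °C
Reagents that add atoms: none
Why: Proposed new method: thermal retro-[4+2] of the dioxinone expels acetone to give acylketene 15, whose C7 carbonyl enolises towards C8 so that the ketene carbon C5, C6, C7=C8 and the enol ether C8a=C4a form a dienylketene that closes C4a–C5 by 6π-electrocyclisation (equivalently, attack of the nucleophilic enol-ether carbon C4a on the ketene) to dienone 16, which tautomerises irreversibly to the phloroglucinol ring. The closest known reactions are the intramolecular trapping of dioxinone-derived acylketenes and the dienylketene electrocyclisation that ends the Danheiser benzannulation, and the neutral medium keeps C2 away from base.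

**Compound list**

1 | 3-bromo-4-methoxybenzaldehyde | COc1ccc(C=O)cc1Br | starting material
2 | 2-bromo-4-(dimethoxymethyl)-1-methoxybenzene | COc1ccc(C(OC)OC)cc1Br | intermediate
3 | 1-bromo-3-methylbut-2-ene (prenyl bromide) | CC(C)=CCBr | starting material
4 | [5-(dimethoxymethyl)-2-methoxyphenyl]lithium | [Li]c1cc(C(OC)OC)ccc1OC | intermediate (not isolated)
5 | 4-(dimethoxymethyl)-1-methoxy-2-(3-methylbut-2-en-1-yl)benzene | COc1ccc(C(OC)OC)cc1CC=C(C)C | intermediate (not isolated)
6 | 4-methoxy-3-(3-methylbut-2-en-1-yl)benzaldehyde | COc1ccc(C=O)cc1CC=C(C)C | intermediate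
7 | (E)-1-methoxy-3-(trimethylsilyloxy)buta-1,3-diene | CO/C=C/C(=C)O[Si](C)(C)C | starting material
8 | (1E,5S)-1-methoxy-5-Ar-5-(trimethylsilyloxy)pent-1-en-3-one | CO/C=C/C(=O)C[C@H](O[Si](C)(C)C)c1ccc(OC)c(CC=C(C)C)c1 | intermediate (not isolated)
9 | (2S)-2-Ar-2,3-dihydro-4H-pyran-4-one | O=C1C=CO[C@H](c2ccc(OC)c(CC=C(C)C)c2)C1 | intermediate
10 | 2,2,6-trimethyl-4H-1,3-dioxin-4-one | CC1=CC(=O)OC(C)(C)O1 | starting material
11 | lithium dienolate of 10 (lithium 2,2-dimethyl-6-methylene-1,3-diox-4-en-4-olate) | [Li]OC1=CC(=C)OC(C)(C)O1 | intermediate (not isolated)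
12 | 2,2-dimethyl-6-methylene-4-(tert-butyldimethylsilyloxy)-1,3-diox-4-ene | C=C1C=C(O[Si](C)(C)C(C)(C)C)OC(C)(C)O1 | intermediate
13 | (2S,6R)-2-Ar-4-(tert-butyldimethylsilyloxy)-6-[(2,2-dimethyl-4-oxo-4H-1,3-dioxin-6-yl)methyl]-3,6-dihydro-2H-pyran (2,6-trans) | O1[C@H](c2ccc(OC)c(CC=C(C)C)c2)CC(O[Si](C)(C)C(C)(C)C)=C[C@H]1CC1=CC(=O)OC(C)(C)O1 | intermediate
14 | (2S)-6-[(2,2-dimethyl-4-oxo-4H-1,3-dioxin-6-yl)methyl]-2-Ar-2,3-dihydro-4H-pyran-4-one | O=C1C=C(CC2=CC(=O)OC(C)(C)O2)O[C@H](c2ccc(OC)c(CC=C(C)C)c2)C1 | intermediate
15 | 4-[(2S)-2-Ar-4-oxo-3,4-dihydro-2H-pyran-6-yl]but-1-ene-1,3-dione (acylketene) | O=C=CC(=O)CC1=CC(=O)C[C@@H](c2ccc(OC)c(CC=C(C)C)c2)O1 | intermediate (not isolated)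
16 | (2S)-7-hydroxy-2-Ar-2,3-dihydro-4H-chromene-4,5(4aH)-dione (C4a epimers) | O=C1C=C(O)C=C2O[C@H](c3ccc(OC)c(CC=C(C)C)c3)CC(=O)C12 | intermediate (not isolated)
17 | (2S)-5,7-dihydroxy-2-[4-methoxy-3-(3-methylbut-2-en-1-yl)phenyl]-2,3-dihydro-4H-chromen-4-one (4'-O-methyllicoflavanone) | COc1ccc([C@@H]2CC(=O)c3c(O)cc(O)cc3O2)cc1CC=C(C)C | target

**Step count and risks**

Total step count: 7. Longest linear sequence: 6 steps (steps 1, 2, 3, 5, 6, 7); step 4 is a one-step side branch.

**Step 7.** The acylketene may be consumed by intermolecular paths (dimerisation, acylation of product phenols) or held reversibly at O1 faster than C4a–C5 closure occurs. The fallback uses known chemistry, sets out from 14 and returns at 17. Compound 14 is heated in toluene with methanol so that the acylketene is captured as the β-keto ester methyl 4-[(2S)-2-Ar-4-oxo-3,4-dihydro-2H-pyran-6-yl]-3-oxobutanoate F1. This ester is then closed by an intramolecular Claisen (Dieckmann-type) condensation, C4a of the vinylogous dienolate attacking the ester carbon, with Mg(OMe)2 in MeOH at room temperature, which is the Claisen mode of cyclisation known for 3,5,7-triketo esters. Acidification should give 17; because this medium is basic, the enantiomeric purity at C2 would have to be checked.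

**Step 5.** Addition to the vinylogous ester may be slow, so that prolonged contact with the silyl triflate ionises the p-alkoxybenzylic C2–O1 bond (ring opening, erosion of ee), or the enol ether regiochemistry needed for step 6 may be lost by hydrolysis. The fallback sets out from 9 and returns at 14, bypassing 13 and the palladium step: the unsaturation is carried as a halide instead of being restored by oxidation. α-Iodination of 9 (I2, pyridine, CH2Cl2; bromine sources are excluded by the prenyl alkene) would give (2S)-5-iodo-2-Ar-2,3-dihydro-4H-pyran-4-one F2, a more electrophilic acceptor. BF3·OEt2-mediated Mukaiyama–Michael addition of 12 at −78 °C and aqueous work-up would give the α-iodo ketone (2S,6R)-5-iodo-6-[(2,2-dimethyl-4-oxo-4H-1,3-dioxin-6-yl)methyl]-2-Ar-tetrahydro-4H-pyran-4-one F3 (numbered as in 9, C5 epimers). Et3N in CH2Cl2 then removes HI, as in the conversion of 3-haloflavanones into flavones, to give 14.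

**Step 3.** Enantioface discrimination may be incomplete for this electron-rich aldehyde, and the acid used for ring closure may ionise the p-alkoxybenzylic carbinol or hydrate the prenyl group. The fallback sets out from 6 and returns at 9, replacing catalysis by stoichiometric reagent control. The enol diisopinocampheylborinate of purchased (E)-4-chlorobut-3-en-2-one (Ipc2BCl, iPr2NEt, Et2O, −78 °C; Ipc antipode chosen for the S carbinol) adds to 6 in a boron aldol reaction to give (1E,5S)-1-chloro-5-hydroxy-5-Ar-pent-1-en-3-one F4. This is cyclised without protic acid by intramolecular oxa-conjugate addition and loss of chloride (TMSOTf, iPr2NEt, CH2Cl2, −78 °C) to give 9.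

**Further compounds**

F1 | step 7 | methyl 4-[(2S)-2-Ar-4-oxo-3,4-dihydro-2H-pyran-6-yl]-3-oxobutanoate | COC(=O)CC(=O)CC1=CC(=O)C[C@@H](c2ccc(OC)c(CC=C(C)C)c2)O1
F2 | step 5 | (2S)-5-iodo-2-Ar-2,3-dihydro-4H-pyran-4-one | O=C1C(I)=CO[C@H](c2ccc(OC)c(CC=C(C)C)c2)C1
F3 | step 5 | (2S,6R)-5-iodo-6-[(2,2-dimethyl-4-oxo-4H-1,3-dioxin-6-yl)methyl]-2-Ar-tetrahydro-4H-pyran-4-one (C5 epimers) | O1[C@H](c2ccc(OC)c(CC=C(C)C)c2)CC(=O)C(I)[C@H]1CC1=CC(=O)OC(C)(C)O1
F4 | step 3 | (1E,5S)-1-chloro-5-hydroxy-5-Ar-pent-1-en-3-one | Cl/C=C/C(=O)C[C@H](O)c1ccc(OC)c(CC=C(C)C)c1
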